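**Assumptions (one line each)**
- The chain in the SMILES is read as 13 CH2 groups between the stereocentre and the ester oxygen, so the target is (S)-14-methylhexadecyl 2,3-dihydroxybenzoate (CIP at C14: long chain > ethyl > methyl > H gives S).
- (S)-DTBM-SEGPHOS is written as the ligand enantiomer that delivers hydride to the Re face of C14; this sense of induction is not known in advance, and the (R)-ligand is used instead if the first run shows the opposite.

**Retrosynthetic overview**
1. Ester C–O bond last: target ⇒ (S)-14-methylhexadecan-1-ol (8) + unprotected 2,3-dihydroxybenzoic acid (9), by Mitsunobu esterification.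
2. C14 stereocentre and C15–C16 bond together: 8 ⇒ achiral 1,1-disubstituted alkene 5, by a proposed CuH-catalysed enantioselective anti-Markovnikov hydromethylation (the new step).
3. C12–C13 bond: 5 ⇒ TBS-protected 12-bromododecanol (3) + methallylmagnesium chloride (4), by Cu-catalysed sp3–sp3 coupling.
4. Rings: none is constructed; the only ring (the catechol arene) is bought intact in 9.

**Route**

Step 1
Reactants: 1, 12-bromododecan-1-ol; 2, tert-butyldimethylsilyl chloride
Product: 3, [(12-bromododecyl)oxy](tert-butyl)dimethylsilane
Conditions: TBSCl (1.1 equiv), imidazole, CH2Cl2, 0 °C → rt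
Reagents that add atoms: TBSCl, CC(C)(C)[Si](C)(C)Cl
Why: Standard imidazole-mediated silylation of a primary alcohol; the primary bromide is inert under these conditions.

Step 2
Reactants: 3, [(12-bromododecyl)oxy](tert-butyl)dimethylsilane; 4, 2-methylallyl(methallyl)magnesium chloride
Product: 5, tert-butyldimethyl[(14-methylpentadec-14-en-1-yl)oxy]silane, TBSO–(CH2)13–C(CH3)=CH2 (achiral)
Conditions: 4 (1.5 equiv, 0.5 M in THF), Li2CuCl4 (3 mol%), THF, –20 °C → rt
Reagents that add atoms: methallylmagnesium chloride, CC(=C)C[Mg]Cl
Why: Kochi-type Cu-catalysed sp3–sp3 cross-coupling of a Grignard reagent with a primary alkyl bromide; methallyl is symmetric so SN2 and SN2′ give the same product, and the TBS ether tolerates the Grignard reagent.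

Step 3
Reactants: 5, tert-butyldimethyl[(14-methylpentadec-14-en-1-yl)oxy]silane; 6, methyl p-toluenesulfonate
Product: 7, (S)-tert-butyldimethyl[(14-methylhexadecyl)oxy]silane
Conditions: Cu(OAc)2 (5 mol%), (S)-DTBM-SEGPHOS (5.5 mol%), (MeO)2MeSiH (3 equiv), MeOTs (2 equiv, syringe pump), LiI (20 mol%), LiOMe (2.5 equiv), THF, 40 °C, 36 h
Reagents that add atoms: methyl p-toluenesulfonate (CH3 donor), COS(=O)(=O)c1ccc(C)cc1 (the silane supplies only H)
Why: Proposed new method: enantioselective anti-Markovnikov hydromethylation of an unactivated 1,1-dialkyl alkene — L*Cu–H adds syn across C14=C15 with Cu on the terminal CH2 and hydride delivered to the Re face of C14 (the ligand quadrants discriminate CH3 from the CH2R chain; this irreversible hydrocupration sets the S centre, which is β to copper and so cannot be scrambled afterwards), the primary alkyl–Cu(I) is then methylated by MeI kept at low steady-state concentration from MeOTs/I– (SN2-type oxidative addition, then C–C reductive elimination), and LiOMe/silane regenerate Cu–H; the closest known reaction types are CuH-catalysed anti-Markovnikov hydroamination of 1,1-disubstituted alkenes (same enantio-determining hydrocupration) and CuH-catalysed hydromethylation of vinylarenes with MeOTs/iodide (same Cu–C methylation), but to my knowledge the combination on an unactivated 1,1-dialkyl alkene to give a β-methyl stereocentre has not been shown.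

Step 4
Reactants: 7, (S)-tert-butyldimethyl[(14-methylhexadecyl)oxy]silane
Product: 8, (S)-14-methylhexadecan-1-ol
Conditions: TBAF (1.2 equiv), THF, rt
Reagents that add atoms: none
Why: Fluoride-mediated Si–O cleavage (desilylation); the remote, non-acidic C14–H centre cannot epimerise.

Step 5
Reactants: 8, (S)-14-methylhexadecan-1-ol; 9, 2,3-dihydroxybenzoic acid
Product: 10, Gentiside C, (S)-14-methylhexadecyl 2,3-dihydroxybenzoate
Conditions: 9 (1.3 equiv), PPh3 (1.2 equiv), DIAD (1.2 equiv, added last, dropwise), THF, 0 °C → rt, Ar
Reagents that add atoms: 2,3-dihydroxybenzoic acid, OC(=O)c1cccc(O)c1O (PPh3 and DIAD leave no atoms)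
Why: Mitsunobu esterification, in which the alcohol (not the acid) is activated so the phenols cannot be acylated, and only the CO2H (pKa ≈ 3) protonates the betaine so the carboxylate is alkylated at the primary carbon while the phenols (pKa ≥ 10, 2-OH hydrogen-bonded) stay free; C14 is 13 carbons away and untouched.

**Compound list**
1 | 12-bromododecan-1-ol | OCCCCCCCCCCCCBr | starting material
2 | tert-butyldimethylsilyl chloride | CC(C)(C)[Si](C)(C)Cl | starting material
3 | [(12-bromododecyl)oxy](tert-butyl)dimethylsilane | CC(C)(C)[Si](C)(C)OCCCCCCCCCCCCBr | intermediate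
4 | 2-methylallylmagnesium chloride | CC(=C)C[Mg]Cl | starting material
5 | tert-butyldimethyl[(14-methylpentadec-14-en-1-yl)oxy]silane | C=C(C)CCCCCCCCCCCCCO[Si](C)(C)C(C)(C)C | intermediate
6 | methyl p-toluenesulfonate | COS(=O)(=O)c1ccc(C)cc1 | starting material
7 | (S)-tert-butyldimethyl[(14-methylhexadecyl)oxy]silane | CC[C@H](C)CCCCCCCCCCCCCO[Si](C)(C)C(C)(C)C | intermediate
8 | (S)-14-methylhexadecan-1-ol | CC[C@H](C)CCCCCCCCCCCCCO | intermediate
9 | 2,3-dihydroxybenzoic acid | OC(=O)c1cccc(O)c1O | starting material
10 | Gentiside C, (S)-14-methylhexadecyl 2,3-dihydroxybenzoate | CC[C@H](C)CCCCCCCCCCCCCOC(=O)c1cccc(O)c1O | target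

**Totals**
- Total step count: 5
- Longest linear sequence: 5 steps (1 → 3 → 5 → 7 → 8 → 10)

**Three steps most likely to fail**

1. Step 3 (proposed hydromethylation).
   - Risks: ee limited by CH3-versus-n-alkyl discrimination, and a remote centre in an oil cannot be upgraded by crystallisation.
   - Risks: Cu–H may reduce MeI faster than it hydrocuprates the unactivated alkene.
   - Risks: protodemetalation would give the iso-C16 (des-methyl) TBS ether, which is essentially inseparable from 7; residual 5 can be removed on AgNO3-silica.
   - Assay: ee of 8 is checked by derivatisation with an enantiopure fluorescent acid and low-temperature RP-HPLC against authentic (S)-8.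
   - Fallback (known chemistry, chiral pool): form (S)-2-methylbutylmagnesium bromide from commercial (S)-1-bromo-2-methylbutane and couple it with bromide 3 under Li2CuCl4 catalysis in THF. This gives 7 directly with the stereocentre bought, and the route rejoins at step 4.

2. Step 5 (Mitsunobu on the unprotected catechol acid).
   - Risks: phenol O-alkylation, or sequestration of PPh3/DIAD by the catechol as a cyclic phosphorane, lowering yield.
   - Fallback: protect the acid instead. Esterify 8 with 2,3-bis(benzyloxy)benzoic acid (EDC·HCl, DMAP, CH2Cl2), then remove both benzyl groups by hydrogenolysis (H2, Pd/C, EtOAc). No alkene is present at that stage.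

3. Step 2 (Cu-catalysed methallyl–alkyl coupling).
   - Risks: Wurtz-type homocoupling of the allylic Grignard reagent, and reduction or elimination of bromide 3, giving incomplete conversion.
   - Fallback: build the isopropenyl terminus by carbonyl olefination. Alkylate lithiated acetone N,N-dimethylhydrazone with 3, hydrolyse to 15-(TBSO)pentadecan-2-one, then Wittig methylenation (Ph3P=CH2) to 5.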